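**Plan**
- Retrosynthesis: after removal of two silyl ethers, the target is cut twice at C-beta in one operation, at the C-beta–O bond to the ring B phenol oxygen and at the C-beta–C-gamma bond. C-beta is then the diazo carbon of a ring A aroyldiazomethane, which comes from the methyl group of acetosyringone.
- Enabling feature: the only stereocentre, C-beta, bears the ring B aryloxy oxygen, the C-gamma CH2OH and the ring A aroyl carbonyl. This is the pattern of an acylcarbene carbon that has taken up an O–H nucleophile and then a one-carbon aldehyde.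
- Forward order: the ring A piece (silylation, diazo transfer) and the ring B piece (silylation of the side-chain alcohol) are made separately, joined with formaldehyde in one acyclic three-component step, then desilylated. No ring is formed at any stage.
- Stereochemistry: S at C-beta is set in the joining step by a chiral phosphoric acid that organises the transient enol and formaldehyde. Afterwards the centre meets only weakly acidic conditions.

Key step: step 4

Assumption: the sense of induction of the phosphoric acid in step 4 cannot be predicted with certainty; the R acid is written, and its equally available mirror image is to be used if a first trial shows that it is the one leading to S.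

**Step 1**
Reactants: 1 acetosyringone, 1-(4-hydroxy-3,5-dimethoxyphenyl)ethanone
Product: 2 1-[4-(tert-butyldimethylsilyloxy)-3,5-dimethoxyphenyl]ethanone
Conditions: TBSCl, imidazole, DMF, 23 °C
Reagents that add atoms: tert-butyldimethylsilyl chloride, CC(C)(C)[Si](C)(C)Cl
Why: Imidazole-promoted silylation of a phenol is routine even between two ortho methoxy groups, and it masks the ring A hydroxyl, which would otherwise compete for the carbene in step 4.

**Step 2**
Reactants: 2 1-[4-(tert-butyldimethylsilyloxy)-3,5-dimethoxyphenyl]ethanone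
Product: 5 2-diazo-1-[4-(tert-butyldimethylsilyloxy)-3,5-dimethoxyphenyl]ethanone, via lithium enolate 3 (not isolated), via trifluoroacetyl diketone 4 (not isolated)
Conditions: LiN(SiMe3)2, THF, −78 °C; CF3CO2CH2CF3, −78 °C; aq HCl work-up; crude 4 then MsN3, Et3N, H2O (1 equiv), MeCN, 23 °C
Reagents that add atoms: methanesulfonyl azide, CS(=O)(=O)N=[N+]=[N-]
Why: This is a detrifluoroacetylative Regitz diazo transfer (Danheiser variant), in which Claisen acylation of the only possible enolate gives an activated 1,3-diketone that takes the diazo group from the sulfonyl azide and loses the trifluoroacetyl group as the N-mesyl amide, the standard way to turn an aryl methyl ketone into its diazomethyl ketone.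

**Step 3**
Reactants: 6 dihydroconiferyl alcohol, 4-(3-hydroxypropyl)-2-methoxyphenol
Product: 7 4-[3-(tert-butyldimethylsilyloxy)propyl]-2-methoxyphenol
Conditions: TBSCl (1.05 equiv), imidazole, CH2Cl2, 0 °C
Reagents that add atoms: tert-butyldimethylsilyl chloride, CC(C)(C)[Si](C)(C)Cl
Why: With one equivalent of silyl chloride at 0 °C the unhindered primary alcohol should be silylated well ahead of the ortho-methoxy, hydrogen-bonded phenol (chemoselective silylation), which blocks the aliphatic hydroxyl that would otherwise insert into the carbene faster than the phenol.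

**Step 4**
Reactants: 5 2-diazo-1-[4-(tert-butyldimethylsilyloxy)-3,5-dimethoxyphenyl]ethanone; 7 4-[3-(tert-butyldimethylsilyloxy)propyl]-2-methoxyphenol; 8 formaldehyde (anhydrous monomer in THF, freshly prepared by cracking commercial paraformaldehyde)
Product: 12 (2S)-2-{4-[3-(tert-butyldimethylsilyloxy)propyl]-2-methoxyphenoxy}-1-[4-(tert-butyldimethylsilyloxy)-3,5-dimethoxyphenyl]-3-hydroxypropan-1-one, via rhodium carbene 9 (not isolated), via oxonium ylide 10 (not isolated), via Z-enol 11 (not isolated)
Conditions: Rh2(OAc)4 (2 mol %), (R)-3,3'-bis(2,4,6-triisopropylphenyl)-1,1'-binaphthyl-2,2'-diyl hydrogen phosphate (10 mol %), 7 (2 equiv), CH2O (5 equiv, about 1 M in THF), 4 Å MS, CH2Cl2, 0 °C, 5 added over 4 h by syringe pump; pH 7 buffer work-up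
Reagents that add atoms: none
Why: Proposed new method: Rh2(OAc)4 (divalent rhodium) should expel dinitrogen from 5 to give the electrophilic aroyl carbene 9, the phenol oxygen of 7 adds to its carbon to give the protic oxonium ylide 10, a 1,4-proton shift gives the Z-enol 11, and 11 attacks formaldehyde 8 through carbon while both are hydrogen-bonded to the phosphoric acid, so that the C-beta–O and C-beta–C-gamma bonds arise in one operation. The closest known reaction type is the Rh2(OAc)4/chiral phosphoric acid three-component coupling of diazo carbonyl compounds with alcohols and imines or aldehydes, in which oxonium ylides or their enols are trapped in Mannich- or aldol-type fashion; untested here is the combination of an acceptor-only aryl diazomethyl ketone, a phenol as the O–H partner and monomeric formaldehyde as the electrophile under enantiocontrol. No ring is closed. The single stereocentre C-beta is set in the C–C bond-forming event, in which the phosphoryl oxygen holds the enol O–H and the P–OH activates formaldehyde in one cyclic array, the 3,3'-aryl groups of the acid block one face of the geometrically defined Z-enol, and the enantiomer of the acid is chosen for attack on the face that gives S; the medium is neutral to weakly acidic, so the enolisable C-beta–H is not epimerised afterwards. The step needs capture by formaldehyde to outrun the 1,2-proton shift to the plain O–H insertion product, and needs the phenol O–H to win over the arene rings, the formaldehyde oxygen and the newly formed primary alcohol as carbene acceptors. This is secured by the small size and high electrophilicity of formaldehyde used in excess, by silylation of every other hydroxyl group in 5 and 7, by the blocked para position of ring B, and by slow addition of 5 to an excess of 7.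

**Step 5**
Reactants: 12 (2S)-2-{4-[3-(tert-butyldimethylsilyloxy)propyl]-2-methoxyphenoxy}-1-[4-(tert-butyldimethylsilyloxy)-3,5-dimethoxyphenyl]-3-hydroxypropan-1-one
Product: 13 (2S)-3-hydroxy-1-(4-hydroxy-3,5-dimethoxyphenyl)-2-[4-(3-hydroxypropyl)-2-methoxyphenoxy]propan-1-one
Conditions: HF·pyridine, pyridine, THF, 0 to 23 °C; pH 7 buffer work-up
Reagents that add atoms: none
Why: Fluoride-driven Si–O cleavage (formation of the strong Si–F bond) should remove both the aryl and the alkyl silyl ether, and the pyridine-buffered, weakly acidic medium avoids enolisation at C-beta, retro-aldol loss of formaldehyde and dehydration, so the configuration set in step 4 is carried through unchanged.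

**Compound list**
1 | acetosyringone, 1-(4-hydroxy-3,5-dimethoxyphenyl)ethanone | CC(=O)c1cc(OC)c(O)c(OC)c1 | starting material
2 | 1-[4-(tert-butyldimethylsilyloxy)-3,5-dimethoxyphenyl]ethanone | CC(=O)c1cc(OC)c(O[Si](C)(C)C(C)(C)C)c(OC)c1 | intermediate
3 | lithium enolate of 2 | [Li+].C=C([O-])c1cc(OC)c(O[Si](C)(C)C(C)(C)C)c(OC)c1 | intermediate (not isolated)
4 | 4,4,4-trifluoro-1-[4-(tert-butyldimethylsilyloxy)-3,5-dimethoxyphenyl]butane-1,3-dione | O=C(CC(=O)C(F)(F)F)c1cc(OC)c(O[Si](C)(C)C(C)(C)C)c(OC)c1 | intermediate (crude, not isolated)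
5 | 2-diazo-1-[4-(tert-butyldimethylsilyloxy)-3,5-dimethoxyphenyl]ethanone | [N-]=[N+]=CC(=O)c1cc(OC)c(O[Si](C)(C)C(C)(C)C)c(OC)c1 | intermediate
6 | dihydroconiferyl alcohol, 4-(3-hydroxypropyl)-2-methoxyphenol | COc1cc(CCCO)ccc1O | starting material
7 | 4-[3-(tert-butyldimethylsilyloxy)propyl]-2-methoxyphenol | COc1cc(CCCO[Si](C)(C)C(C)(C)C)ccc1O | intermediate
8 | formaldehyde (monomer, from paraformaldehyde) | C=O | starting material
9 | rhodium carbene of 5 (carbene carbon on one rhodium of Rh2(OAc)4; the acetates and the second rhodium are not drawn) | COc1cc(C(=O)C=[Rh])cc(OC)c1O[Si](C)(C)C(C)(C)C | intermediate (not isolated)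
10 | protic oxonium ylide from 9 and 7 | COc1cc(CCCO[Si](C)(C)C(C)(C)C)ccc1[OH+][CH-]C(=O)c1cc(OC)c(O[Si](C)(C)C(C)(C)C)c(OC)c1 | intermediate (not isolated)
11 | (Z)-2-{4-[3-(tert-butyldimethylsilyloxy)propyl]-2-methoxyphenoxy}-1-[4-(tert-butyldimethylsilyloxy)-3,5-dimethoxyphenyl]ethen-1-ol | COc1cc(CCCO[Si](C)(C)C(C)(C)C)ccc1O/C=C(\O)c1cc(OC)c(O[Si](C)(C)C(C)(C)C)c(OC)c1 | intermediate (not isolated)
12 | (2S)-2-{4-[3-(tert-butyldimethylsilyloxy)propyl]-2-methoxyphenoxy}-1-[4-(tert-butyldimethylsilyloxy)-3,5-dimethoxyphenyl]-3-hydroxypropan-1-one | COc1cc(CCCO[Si](C)(C)C(C)(C)C)ccc1O[C@@H](CO)C(=O)c1cc(OC)c(O[Si](C)(C)C(C)(C)C)c(OC)c1 | intermediate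
13 | (2S)-3-hydroxy-1-(4-hydroxy-3,5-dimethoxyphenyl)-2-[4-(3-hydroxypropyl)-2-methoxyphenoxy]propan-1-one | COc1cc(CCCO)ccc1O[C@@H](CO)C(=O)c1cc(OC)c(O)c(OC)c1 | target

**Count**
Total steps: 5. Longest linear sequence: 4 steps (steps 1, 2, 4 and 5 from acetosyringone); step 3 is a one-step branch.

**Steps most likely to fail**

Step 4. The proton shift, or acid-mediated tautomerisation of the enol, may outrun capture by formaldehyde so that only plain O–H insertion occurs. The capture may also be poorly face-selective, or the carbene may be lost to dimerisation or to the alcohol of the product. The fallback is an auxiliary-controlled aldol route of known chemistry that sets out from 7 and returns at 12.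
- Phenol 7 is alkylated with bromoacetic acid (NaH, THF, Williamson ether synthesis) to 2-{4-[3-(tert-butyldimethylsilyloxy)propyl]-2-methoxyphenoxy}acetic acid F1.
- F1 is activated as its mixed pivalic anhydride F2 (PivCl, Et3N, THF, −20 °C), which acylates (R)-4-benzyl-2-oxazolidinone (LiCl, Et3N) to give the N-acyl oxazolidinone F3.
- Soft enolisation (Bu2BOTf, iPr2NEt, CH2Cl2, −78 °C) gives the Z dibutylboron enolate F4.
- F4 adds to 4-(tert-butyldimethylsilyloxy)-3,5-dimethoxybenzaldehyde F5 (from commercial syringaldehyde, TBSCl, imidazole) in an Evans syn-aldol reaction. After H2O2/pH 7 buffer work-up this should give the 2R,3S adduct F6.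
- LiBH4 (THF, MeOH, 0 °C) removes the auxiliary reductively to give the (1S,2S)-diol F7.
- DDQ (CH2Cl2, 23 °C) should oxidise only the electron-rich benzylic secondary alcohol, which gives 12.

Here the R auxiliary fixes C-beta, which becomes S once the imide carbonyl carbon has been reduced to the C-gamma hydroxymethyl group.

Step 5. Cleavage of the hindered ring A silyl ether may be slow, and prolonged exposure may bring retro-aldol loss of formaldehyde, dehydration or enolisation at C-beta. The fallback sets out from 12 and returns at 13, replacing the single global fluoride treatment by two orthogonal, milder unmasking operations. KHF2 in MeOH at 23 °C removes the phenolic silyl ether selectively to give (2S)-2-{4-[3-(tert-butyldimethylsilyloxy)propyl]-2-methoxyphenoxy}-3-hydroxy-1-(4-hydroxy-3,5-dimethoxyphenyl)propan-1-one F8. The remaining primary alkyl silyl ether is then removed by acid-catalysed methanolysis (PPTS, MeOH, 23 to 40 °C), giving 13.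

Step 2. Trifluoroacetylation of the electron-rich enolate may be incomplete, or the activated aryl silyl ether may be lost in the basic aqueous diazo-transfer medium. The fallback sets out from 2 and returns at 5. α-Bromination with PhNMe3Br3 (THF, 0 °C) gives 2-bromo-1-[4-(tert-butyldimethylsilyloxy)-3,5-dimethoxyphenyl]ethanone F9. Treatment of F9 with N,N'-ditosylhydrazine and DBU (THF, 0 °C) should give 5 by N-alkylation followed by two eliminations of p-toluenesulfinate.

**Further compounds**
F1 | step 4 | 2-{4-[3-(tert-butyldimethylsilyloxy)propyl]-2-methoxyphenoxy}acetic acid | COc1cc(CCCO[Si](C)(C)C(C)(C)C)ccc1OCC(=O)O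
F2 | step 4 | pivalic 2-{4-[3-(tert-butyldimethylsilyloxy)propyl]-2-methoxyphenoxy}acetic anhydride | COc1cc(CCCO[Si](C)(C)C(C)(C)C)ccc1OCC(=O)OC(=O)C(C)(C)C
F3 | step 4 | (4R)-4-benzyl-3-(2-{4-[3-(tert-butyldimethylsilyloxy)propyl]-2-methoxyphenoxy}acetyl)-1,3-oxazolidin-2-one | COc1cc(CCCO[Si](C)(C)C(C)(C)C)ccc1OCC(=O)N1[C@H](Cc2ccccc2)COC1=O
F4 | step 4 | Z dibutylboron enolate of F3 | COc1cc(CCCO[Si](C)(C)C(C)(C)C)ccc1O/C=C(\OB(CCCC)CCCC)N1[C@H](Cc2ccccc2)COC1=O
F5 | step 4 | 4-(tert-butyldimethylsilyloxy)-3,5-dimethoxybenzaldehyde | COc1cc(C=O)cc(OC)c1O[Si](C)(C)C(C)(C)C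
F6 | step 4 | (4R)-4-benzyl-3-[(2R,3S)-2-{4-[3-(tert-butyldimethylsilyloxy)propyl]-2-methoxyphenoxy}-3-[4-(tert-butyldimethylsilyloxy)-3,5-dimethoxyphenyl]-3-hydroxypropanoyl]-1,3-oxazolidin-2-one | COc1cc(CCCO[Si](C)(C)C(C)(C)C)ccc1O[C@H]([C@@H](O)c1cc(OC)c(O[Si](C)(C)C(C)(C)C)c(OC)c1)C(=O)N1[C@H](Cc2ccccc2)COC1=O
F7 | step 4 | (1S,2S)-2-{4-[3-(tert-butyldimethylsilyloxy)propyl]-2-methoxyphenoxy}-1-[4-(tert-butyldimethylsilyloxy)-3,5-dimethoxyphenyl]propane-1,3-diol | COc1cc(CCCO[Si](C)(C)C(C)(C)C)ccc1O[C@@H](CO)[C@@H](O)c1cc(OC)c(O[Si](C)(C)C(C)(C)C)c(OC)c1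
F8 | step 5 | (2S)-2-{4-[3-(tert-butyldimethylsilyloxy)propyl]-2-methoxyphenoxy}-3-hydroxy-1-(4-hydroxy-3,5-dimethoxyphenyl)propan-1-one | COc1cc(CCCO[Si](C)(C)C(C)(C)C)ccc1O[C@@H](CO)C(=O)c1cc(OC)c(O)c(OC)c1
F9 | step 2 | 2-bromo-1-[4-(tert-butyldimethylsilyloxy)-3,5-dimethoxyphenyl]ethanone | O=C(CBr)c1cc(OC)c(O[Si](C)(C)C(C)(C)C)c(OC)c1
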